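**Retrosynthetic overview**
1. Numbering: lactone C1(=O), C2, enol C3, C4 (quaternary, Me). Ring A = C5–C6–C7(OH)–C8(Me)–C9(OH)–C10. Ring B = C4–C5–C10–C11=C12–C13. Bridge C14–C15=C16–C17. Cyclohexene C18(Me)–C19=C20(Me)–C21(Et)–C22–C23 (spiro); C24(=O).
2. Endgame: the cyclohexene and the 11-membered ring close together in a biomimetic intramolecular Diels–Alder reaction (5-methylene tetronate + C18–C21 diene). C2–C3 comes from a lithiated tetronate and the C3 aldehyde, and C15=C16 from a Z-Wittig reaction. The C13 arm comes from axial vinyl addition to a C11 enone, and C11=C12 from the enol triflate.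
3. Key disconnection: rings A and B are removed together. Ring A goes back to the cyclobutanone C7(=O)–C8–C9–C10. Rhodium cuts C7–C10 and sews in the vinyl group C5=C6 that sits on C4 (4 → 6), with C10–C11–C12–C13–C4 as the tether that becomes ring B.
4. Enabling feature: in ring A, four contiguous atoms carry all the functionality (C7–O, the all-cis C8-Me/C9-O pair, and C10). This is the pattern of a ketene/enol-ether [2+2] cyclobutanone. The other two ring atoms, C5–C6, are a bare CH–CH2 pair, which is a vinyl group.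
5. Fragments: the cyclobutanone comes from methylketene and a chiral vinyl ether. C4 comes from geraniol by epoxidation and epoxy silyl ether rearrangement. The fragments are joined by an aldol reaction (C10–C11). Ring order: cyclobutane → A + B → cyclohexene + macrocycle.

Key step: step 10

Remark: the 3-acyltetronic acid formed in step 33 is written as the exocyclic enol tautomer of the target. Carbinol 45 is an inconsequential C3 epimer mixture.

**Step 1**
Reactants: 1 geraniol
Product: 2 (2S,3S)-2,3-epoxygeraniol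
Conditions: Ti(OiPr)4 (5 mol %), L-(+)-diethyl tartrate (6 mol %), t-BuOOH, 4 Å MS, CH2Cl2, −20 °C
Reagents that add atoms: tert-butyl hydroperoxide, CC(C)(C)OO
Why: Sharpless asymmetric epoxidation; the L-(+)-tartrate complex oxidises one face of the allylic alkene only and leaves the remote alkene alone, which creates the stereocentre that becomes C4.

**Step 2**
Reactants: 2 (2S,3S)-2,3-epoxygeraniol
Product: 3 (2S,3S)-2,3-epoxygeranyl tert-butyldimethylsilyl ether
Conditions: TBSCl, imidazole, DMF, 0 °C to rt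
Reagents that add atoms: tert-butyldimethylsilyl chloride, CC(C)(C)[Si](C)(C)Cl
Why: Standard silylation of the primary alcohol, which provides the siloxymethyl group that migrates in step 3 and later serves as masked C3.

**Step 3**
Reactants: 3 epoxy silyl ether
Product: 4 (S)-2-[(tert-butyldimethylsilyloxy)methyl]-2,6-dimethylhept-5-enal
Conditions: methylaluminium bis(4-bromo-2,6-di-tert-butylphenoxide) (20 mol %), CH2Cl2, −78 °C
Reagents that add atoms: none
Why: Lewis-acid-induced epoxy silyl ether rearrangement (semipinacol type); the tertiary C–O bond opens and CH2OTBS shifts anti-periplanar with inversion, so the epoxide configuration is carried stereospecifically into quaternary C4.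

**Step 4**
Reactants: 4 aldehyde
Product: 5 (R)-3-[(tert-butyldimethylsilyloxy)methyl]-3,7-dimethylocta-1,6-diene
Conditions: Ph3PCH3Br, KOtBu, THF, 0 °C to rt
Reagents that add atoms: methyltriphenylphosphonium bromide, C[P+](c1ccccc1)(c1ccccc1)c1ccccc1.[Br-]
Why: Wittig methylenation of the non-enolisable aldehyde installs the vinyl group C5=C6 without touching C4.

**Step 5**
Reactants: 5 diene
Product: 6 (R)-4-[(tert-butyldimethylsilyloxy)methyl]-4-methylhex-5-enal
Conditions: O3 (1 equiv), pyridine, CH2Cl2, −78 °C; then Me2S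
Reagents that add atoms: ozone, [O-][O+]=O
Why: Chemoselective ozonolysis; the electron-rich trisubstituted alkene should react well before the neopentyl vinyl group, which releases the C11 aldehyde.

**Step 6**
Reactants: 7 (R)-1-phenylethanol
Product: 8 (R)-1-phenylethyl vinyl ether
Conditions: vinyl acetate, [Ir(cod)Cl]2 (1 mol %), Na2CO3, toluene, 100 °C
Reagents that add atoms: vinyl acetate, C=COC(C)=O
Why: Iridium-catalysed vinyl transfer gives an enol ether whose chiral, hydrogenolysable O-substituent later serves as the C9 protecting group.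

**Step 7**
Reactants: 8 (R)-1-phenylethyl vinyl ether; 9 propionyl chloride
Product: 11 (2R,3R)-2-methyl-3-[(R)-1-phenylethoxy]cyclobutan-1-one (cis), via methylketene 10 (not isolated)
Conditions: i-Pr2NEt, MeCN, 60 °C, slow addition of 9; chromatographic separation of the two cis adducts
Reagents that add atoms: none
Why: Ketene–enol ether [2+2] cycloaddition; the carbonyl carbon bonds to the CH2 terminus, the orthogonal approach places the methyl group cis to the alkoxy group (C8/C9), and the auxiliary turns the two cis antipodes into separable diastereomers, which sets the absolute configuration.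

**Step 8**
Reactants: 11 cyclobutanone; 6 aldehyde
Product: 13 aldol adduct (C8/C9 cis, C9/C10 trans, C10/C11 anti; chain C11(OH)–C12H2–C13H2–C4(Me)(CH2OTBS)(CH=CH2)), via lithium enolate 12 (not isolated)
Conditions: LDA, THF, −78 °C; then 6, −78 °C; AcOH quench at −78 °C
Reagents that add atoms: none
Why: Kinetic aldol addition; LDA removes a proton from the CH2 side only, the aldehyde approaches anti to the neighbouring C9 alkoxy group (this sets C10), a closed transition state of the ring enolate gives the anti carbinol, and C11 is erased later in step 15.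

**Step 9**
Reactants: 13 aldol adduct
Product: 14 C11 triethylsilyl ether of 13
Conditions: TESCl, imidazole, CH2Cl2, 0 °C
Reagents that add atoms: chlorotriethylsilane, CC[Si](CC)(CC)Cl
Why: Mild silylation blocks retro-aldol cleavage and gives a group that can be removed selectively beside TBS ethers.

**Step 10**
Reactants: 14 cyclobutanone with tethered vinyl group
Product: 15 trans-decalone (C7 ketone, axial C8-Me, equatorial C9 1-phenylethoxy, axial C11-OTES, axial C4-Me, equatorial C4-CH2OTBS)
Conditions: [Rh(cod)2]BF4 (10 mol %), (R)-DTBM-SEGPHOS (12 mol %), 1,4-dioxane, 40 °C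
Reagents that add atoms: none
Why: Cationic monovalent rhodium adds oxidatively and reversibly into the strained acyl–alkyl bond C7–C10, the tethered vinyl group inserts so that C10 bonds to C5, and reductive elimination joins C6 to the acyl carbon C7, so the four-membered ring C7–C8–C9–C10 becomes ring A by uptake of C5 and C6. The closest known reaction type is the intramolecular carboacylation ("cut-and-sew") of cyclobutanones that carry an alkene on the α-carbon, which gives trans-fused bicyclic cyclohexanones under these mild conditions. Ring B closes by 6-exo carbometalation along the tether C10–C11–C12–C13–C4, and ring A closes by two-atom ring expansion in the final C–C reductive elimination. C10 keeps its configuration because both metal steps proceed with retention, and the new centre C5 is set trans by a chair-like tether with equatorial CH2OTBS and axial OTES, reinforced by the matched ligand. C8 and C9 are not touched because the medium is neutral, so the contra-thermodynamic axial methyl group survives. The step needs C7–C10 rather than C7–C8 cleavage, fused rather than bridged insertion and no decarbonylation; only the C10-bound metal can reach the single alkene of the substrate, the 6-exo mode is shorter than the 7-endo mode, and ring strain allows a temperature at which CO loss is slow.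

**Step 11**
Reactants: 15 decalone
Product: 16 C7 equatorial alcohol
Conditions: NaBH4, MeOH/CH2Cl2, −40 °C
Reagents that add atoms: none
Why: Ketone reduction by axial hydride attack from the face opposite the axial C8 methyl group gives the equatorial C7 alcohol cis to C8-Me and C9-O, and it also removes the risk of C8 epimerisation.

**Step 12**
Reactants: 16 alcohol
Product: 17 C7,C9-diol
Conditions: H2 (1 atm), Pd(OH)2/C, EtOAc, rt
Reagents that add atoms: none
Why: Hydrogenolysis of the benzylic ether is clean at this stage because the molecule has no C=C bond, and silyl ethers tolerate EtOAc.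

**Step 13**
Reactants: 17 diol
Product: 18 C7,C9-bis(TBS) ether
Conditions: TBSOTf (2.5 equiv), 2,6-lutidine, CH2Cl2, 0 °C
Reagents that add atoms: tert-butyldimethylsilyl triflate, CC(C)(C)[Si](C)(C)OS(=O)(=O)C(F)(F)F
Why: Silyl triflate silylation protects both hindered secondary alcohols with groups that fall together in the last step.

**Step 14**
Reactants: 18 tetrasilyl ether
Product: 19 C11 alcohol
Conditions: PPTS (cat.), MeOH/CH2Cl2, 0 °C
Reagents that add atoms: none
Why: Acid-catalysed methanolysis removes the far more labile triethylsilyl ether selectively beside three TBS ethers.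

**Step 15**
Reactants: 19 alcohol
Product: 20 C11 ketone
Conditions: Dess–Martin periodinane, NaHCO3, CH2Cl2, rt
Reagents that add atoms: none
Why: Buffered Dess–Martin oxidation avoids β-elimination of the C9 silyloxy group, and the trans ring fusion is also the thermodynamic one at C10.

**Step 16**
Reactants: 20 ketone
Product: 22 C11 enone (C12=C13), via lithium enolate 21 (not isolated)
Conditions: LDA, THF, −78 °C; then N-tert-butylbenzenesulfinimidoyl chloride, −78 °C
Reagents that add atoms: none
Why: Mukaiyama dehydrogenation; kinetic deprotonation at C12H2 rather than at the ring-fusion CH fixes the regiochemistry, and the sulfilimine intermediate eliminates at low temperature.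

**Step 17**
Reactants: 22 enone
Product: 24 C11 enol triflate with axial C13 vinyl group, via magnesium enolate 23 (not isolated)
Conditions: CH2=CHMgBr, CuBr·SMe2 (20 mol %), THF/Me2S, −78 to −40 °C; then PhNTf2, −40 °C to rt
Reagents that add atoms: vinylmagnesium bromide, C=C[Mg]Br; N-phenylbis(trifluoromethanesulfonimide), O=S(=O)(N(c1ccccc1)S(=O)(=O)C(F)(F)F)C(F)(F)F
Why: Copper-catalysed conjugate addition with enolate trapping; axial attack anti to the axial C4 methyl group sets C13 cis to the C4 CH2OTBS arm, and trapping gives the C11=C12 enol triflate regiospecifically.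

**Step 18**
Reactants: 24 enol triflate
Product: 25 Δ11-octalin with C13 vinyl group
Conditions: Pd(OAc)2 (5 mol %), PPh3 (10 mol %), HCO2H, Et3N, DMF, 60 °C
Reagents that add atoms: none
Why: Palladium-catalysed formate reduction of the enol triflate replaces OTf by H and leaves the C11=C12 alkene exactly where the target has it.

**Step 19**
Reactants: 25 diene
Product: 27 primary alcohol (C13–CH2CH2OH), via B-alkyl-9-BBN adduct 26 (not isolated)
Conditions: 9-BBN, THF, 0 °C to rt; then H2O2, NaOH
Reagents that add atoms: hydrogen peroxide, OO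
Why: Hydroboration–oxidation; the bulky borane adds anti-Markovnikov to the monosubstituted vinyl group much faster than to the ring alkene.

**Step 20**
Reactants: 27 alcohol
Product: 28 C15 aldehyde (C13–CH2–CHO)
Conditions: Dess–Martin periodinane, NaHCO3, CH2Cl2, 0 °C
Reagents that add atoms: none
Why: Neutral Dess–Martin oxidation stops at the aldehyde and does not move the ring alkene.

**Step 21**
Reactants: 29 (E)-2-methylpent-2-enal; 30 ethyl 2-(triphenylphosphoranylidene)propanoate
Product: 31 ethyl (2E,4E)-2,4-dimethylhepta-2,4-dienoate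
Conditions: toluene, 80 °C
Reagents that add atoms: none
Why: The Wittig reaction of a stabilised ylide is E-selective, which gives the C18=C19 geometry beside the existing E C20=C21 alkene.

**Step 22**
Reactants: 31 dienoate
Product: 32 (2E,4E)-2,4-dimethylhepta-2,4-dien-1-ol
Conditions: i-Bu2AlH (2.2 equiv), CH2Cl2, −78 °C
Reagents that add atoms: none
Why: 1,2-Reduction of the ester with diisobutylaluminium hydride leaves the diene geometry intact.

**Step 23**
Reactants: 32 dienol
Product: 33 (2E,4E)-1-bromo-2,4-dimethylhepta-2,4-diene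
Conditions: CBr4, PPh3, CH2Cl2, −20 °C
Reagents that add atoms: carbon tetrabromide, BrC(Br)(Br)Br
Why: The Appel reaction converts the allylic alcohol under neutral conditions without allylic transposition.

**Step 24**
Reactants: 33 allylic bromide
Product: 34 [(3E,5E)-3,5-dimethylocta-3,5-dien-1-yl]triphenylphosphonium bromide
Conditions: Ph3PCH3Br, n-BuLi, THF, −78 °C; then the ylide solution is added slowly to 33, −78 °C to rt
Reagents that add atoms: methyltriphenylphosphonium bromide, C[P+](c1ccccc1)(c1ccccc1)c1ccccc1.[Br-]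
Why: SN2 alkylation of methylenetriphenylphosphorane adds C16 and delivers the homoallylic phosphonium salt directly.

**Step 25**
Reactants: 34 phosphonium bromide; 28 aldehyde
Product: 36 decalin with the full (15Z,18E,20E) side chain, via phosphonium ylide 35 (not isolated)
Conditions: NaHMDS, THF, −78 °C; then 28, −78 °C to rt
Reagents that add atoms: none
Why: The salt-free Wittig reaction of a non-stabilised ylide is Z-selective and sets the C15=C16 geometry.

**Step 26**
Reactants: 36 tris(TBS) ether
Product: 37 primary C3 alcohol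
Conditions: HF·pyridine, pyridine, THF, 0 °C
Reagents that add atoms: none
Why: Buffered fluoride desilylation removes the primary TBS ether ahead of the two secondary ethers, which are flanked by the axial methyl group.

**Step 27**
Reactants: 37 alcohol
Product: 38 C3 aldehyde
Conditions: Dess–Martin periodinane, NaHCO3, CH2Cl2, rt
Reagents that add atoms: none
Why: Dess–Martin oxidation gives a neopentyl aldehyde that cannot epimerise.

**Step 28**
Reactants: 39 4-methoxyfuran-2(5H)-one
Product: 41 5-[(dimethylamino)methyl]-4-methoxyfuran-2(5H)-one (racemic), via lithium furanolate 40 (not isolated)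
Conditions: LDA, THF, −78 °C; then dimethylmethyleneammonium iodide, −78 °C to rt
Reagents that add atoms: dimethylmethyleneammonium iodide, C=[N+](C)C.[I-]
Why: Mannich reaction of the γ-deprotonated tetronate (an aromatic 2-oxidofuran) with Eschenmoser's salt places the future C22 on C23.

**Step 29**
Reactants: 41 Mannich base
Product: 43 4-methoxy-5-methylenefuran-2(5H)-one, via ammonium iodide 42 (not isolated)
Conditions: MeI, CH2Cl2, rt; then aq. NaHCO3
Reagents that add atoms: none
Why: Quaternisation followed by E1cB (Hofmann-type) elimination unveils the exocyclic methylene dienophile.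

**Step 30**
Reactants: 43 methylene tetronate; 38 aldehyde
Product: 45 C3 carbinol (epimer mixture), via 3-lithiotetronate 44 (not isolated)
Conditions: LDA, THF, −78 °C; then 38, −78 °C; AcOH quench
Reagents that add atoms: none
Why: The only acidic position left is the vinylic C2–H, and 1,2-addition of the lithiated tetronate to the aldehyde forms C2–C3.

**Step 31**
Reactants: 45 carbinol
Product: 46 3-acyl-4-methoxy-5-methylene tetronate
Conditions: Dess–Martin periodinane, CH2Cl2, rt
Reagents that add atoms: none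
Why: Dess–Martin oxidation merges both C3 epimers into the ketone and further activates the dienophile.

**Step 32**
Reactants: 46 tetraene
Product: 47 macrocyclic spirotetronate methyl ether (bis-TBS)
Conditions: toluene (high dilution), BHT, 130 °C, sealed tube
Reagents that add atoms: none
Why: Intramolecular Diels–Alder reaction of a 5-methylene tetronate with a tethered diene, as in the presumed biosynthesis; suprafacial addition to the (E,E)-diene places the C17 arm and the ethyl group cis (C18, C21), and the short Z-configured bridge should allow only the folding with the lactone oxygen endo, which sets C23.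

**Step 33**
Reactants: 47 methyl tetronate
Product: 48 bis-TBS ether of the target
Conditions: LiCl, DMSO, 60 °C; then 1 M HCl
Reagents that add atoms: none
Why: SN2 demethylation of the vinylogous carbonate by chloride frees the acyltetronic acid without touching silyl ethers or alkenes.

**Step 34**
Reactants: 48 bis-TBS ether
Product: 49 target CNP0259772.1
Conditions: HF (48 % aq.), MeCN, 0 °C to rt
Reagents that add atoms: none
Why: Fluoride-induced desilylation releases the C7 and C9 alcohols, and no stereocentre is affected.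

**Compound list**
1 | geraniol | CC(C)=CCC/C(C)=C/CO | starting material
2 | (2S,3S)-2,3-epoxygeraniol | OC[C@@H]1O[C@@]1(C)CCC=C(C)C | intermediate
3 | (2S,3S)-2,3-epoxygeranyl TBS ether | CC(C)(C)[Si](C)(C)OC[C@@H]1O[C@@]1(C)CCC=C(C)C | intermediate
4 | (S)-2-[(TBS-oxy)methyl]-2,6-dimethylhept-5-enal | CC(C)(C)[Si](C)(C)OC[C@@](CCC=C(C)C)(C)C=O | intermediate
5 | (R)-3-[(TBS-oxy)methyl]-3,7-dimethylocta-1,6-diene | CC(C)(C)[Si](C)(C)OC[C@@](CCC=C(C)C)(C)C=C | intermediate
6 | (R)-4-[(TBS-oxy)methyl]-4-methylhex-5-enal | CC(C)(C)[Si](C)(C)OC[C@@](CCC=O)(C)C=C | intermediate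
7 | (R)-1-phenylethanol | C[C@@H](O)c1ccccc1 | starting material
8 | (R)-1-phenylethyl vinyl ether | C=CO[C@H](C)c1ccccc1 | intermediate
9 | propionyl chloride | CCC(=O)Cl | starting material
10 | methylketene | CC=C=O | intermediate
11 | (2R,3R)-2-methyl-3-[(R)-1-phenylethoxy]cyclobutanone | O=C1[C@H](C)[C@H](O[C@H](C)c2ccccc2)C1 | intermediate
12 | lithium enolate of 11 (C7=C10) | [Li]OC=1[C@H](C)[C@H](O[C@H](C)c2ccccc2)C=1 | intermediate
13 | aldol adduct (C9/C10 trans, C10/C11 anti) | O=C1[C@H](C)[C@H](O[C@H](C)c2ccccc2)[C@H]1[C@@H](O)CC[C@@](C)(CO[Si](C)(C)C(C)(C)C)C=C | intermediate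
14 | C11 TES ether of 13 | O=C1[C@H](C)[C@H](O[C@H](C)c2ccccc2)[C@H]1[C@@H](O[Si](CC)(CC)CC)CC[C@@](C)(CO[Si](C)(C)C(C)(C)C)C=C | intermediate
15 | trans-decalone (C7 ketone) | CC(C)(C)[Si](C)(C)OC[C@@]1(C)[C@@H]2CC(=O)[C@H](C)[C@H](O[C@H](C)c3ccccc3)[C@H]2[C@@H](O[Si](CC)(CC)CC)CC1 | intermediate
16 | C7 equatorial alcohol | CC(C)(C)[Si](C)(C)OC[C@@]1(C)[C@@H]2C[C@H](O)[C@H](C)[C@H](O[C@H](C)c3ccccc3)[C@H]2[C@@H](O[Si](CC)(CC)CC)CC1 | intermediate
17 | C7,C9-diol | CC(C)(C)[Si](C)(C)OC[C@@]1(C)[C@@H]2C[C@H](O)[C@H](C)[C@H](O)[C@H]2[C@@H](O[Si](CC)(CC)CC)CC1 | intermediate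
18 | C7,C9-bis(TBS) ether | CC(C)(C)[Si](C)(C)OC[C@@]1(C)[C@@H]2C[C@H](O[Si](C)(C)C(C)(C)C)[C@H](C)[C@H](O[Si](C)(C)C(C)(C)C)[C@H]2[C@@H](O[Si](CC)(CC)CC)CC1 | intermediate
19 | C11 axial alcohol | CC(C)(C)[Si](C)(C)OC[C@@]1(C)[C@@H]2C[C@H](O[Si](C)(C)C(C)(C)C)[C@H](C)[C@H](O[Si](C)(C)C(C)(C)C)[C@H]2[C@@H](O)CC1 | intermediate
20 | C11 ketone | CC(C)(C)[Si](C)(C)OC[C@@]1(C)[C@@H]2C[C@H](O[Si](C)(C)C(C)(C)C)[C@H](C)[C@H](O[Si](C)(C)C(C)(C)C)[C@H]2C(=O)CC1 | intermediate
21 | lithium enolate of 20 (C11=C12) | CC(C)(C)[Si](C)(C)OC[C@@]1(C)[C@@H]2C[C@H](O[Si](C)(C)C(C)(C)C)[C@H](C)[C@H](O[Si](C)(C)C(C)(C)C)[C@H]2C(O[Li])=CC1 | intermediate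
22 | C11 enone (C12=C13) | CC(C)(C)[Si](C)(C)OC[C@@]1(C)[C@@H]2C[C@H](O[Si](C)(C)C(C)(C)C)[C@H](C)[C@H](O[Si](C)(C)C(C)(C)C)[C@H]2C(=O)C=C1 | intermediate
23 | magnesium enolate after vinyl addition | CC(C)(C)[Si](C)(C)OC[C@@]1(C)[C@@H]2C[C@H](O[Si](C)(C)C(C)(C)C)[C@H](C)[C@H](O[Si](C)(C)C(C)(C)C)[C@H]2C(O[Mg]Br)=C[C@H]1C=C | intermediate
24 | C11 enol triflate, C13 vinyl | CC(C)(C)[Si](C)(C)OC[C@@]1(C)[C@@H]2C[C@H](O[Si](C)(C)C(C)(C)C)[C@H](C)[C@H](O[Si](C)(C)C(C)(C)C)[C@H]2C(OS(=O)(=O)C(F)(F)F)=C[C@H]1C=C | intermediate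
25 | Δ11-octalin, C13 vinyl | CC(C)(C)[Si](C)(C)OC[C@@]1(C)[C@@H]2C[C@H](O[Si](C)(C)C(C)(C)C)[C@H](C)[C@H](O[Si](C)(C)C(C)(C)C)[C@H]2C=C[C@H]1C=C | intermediate
26 | B-alkyl-9-BBN adduct of 25 | CC(C)(C)[Si](C)(C)OC[C@@]1(C)[C@@H]2C[C@H](O[Si](C)(C)C(C)(C)C)[C@H](C)[C@H](O[Si](C)(C)C(C)(C)C)[C@H]2C=C[C@H]1CCB3C4CCCC3CCC4 | intermediate
27 | C15 primary alcohol | CC(C)(C)[Si](C)(C)OC[C@@]1(C)[C@@H]2C[C@H](O[Si](C)(C)C(C)(C)C)[C@H](C)[C@H](O[Si](C)(C)C(C)(C)C)[C@H]2C=C[C@H]1CCO | intermediate
28 | C15 aldehyde | CC(C)(C)[Si](C)(C)OC[C@@]1(C)[C@@H]2C[C@H](O[Si](C)(C)C(C)(C)C)[C@H](C)[C@H](O[Si](C)(C)C(C)(C)C)[C@H]2C=C[C@H]1CC=O | intermediate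
29 | (E)-2-methylpent-2-enal | CC/C=C(\C)C=O | starting material
30 | ethyl 2-(triphenylphosphoranylidene)propanoate | CCOC(=O)C(C)=P(c1ccccc1)(c1ccccc1)c1ccccc1 | starting material
31 | ethyl (2E,4E)-2,4-dimethylhepta-2,4-dienoate | CC/C=C(C)/C=C(\C)C(=O)OCC | intermediate
32 | (2E,4E)-2,4-dimethylhepta-2,4-dien-1-ol | CC/C=C(C)/C=C(\C)CO | intermediate
33 | (2E,4E)-1-bromo-2,4-dimethylhepta-2,4-diene | CC/C=C(C)/C=C(\C)CBr | intermediate
34 | [(3E,5E)-3,5-dimethylocta-3,5-dienyl]triphenylphosphonium bromide | CC/C=C(C)/C=C(\C)CC[P+](c1ccccc1)(c1ccccc1)c1ccccc1.[Br-] | intermediate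
35 | ylide of 34 | CC/C=C(C)/C=C(\C)CC=P(c1ccccc1)(c1ccccc1)c1ccccc1 | intermediate
36 | decalin with (15Z,18E,20E) side chain, tris-TBS | CC(C)(C)[Si](C)(C)OC[C@@]1(C)[C@@H]2C[C@H](O[Si](C)(C)C(C)(C)C)[C@H](C)[C@H](O[Si](C)(C)C(C)(C)C)[C@H]2C=C[C@H]1C/C=C\C/C(C)=C/C(C)=C/CC | intermediate
37 | C3 primary alcohol | OC[C@@]1(C)[C@@H]2C[C@H](O[Si](C)(C)C(C)(C)C)[C@H](C)[C@H](O[Si](C)(C)C(C)(C)C)[C@H]2C=C[C@H]1C/C=C\C/C(C)=C/C(C)=C/CC | intermediate
38 | C3 aldehyde | O=C[C@@]1(C)[C@@H]2C[C@H](O[Si](C)(C)C(C)(C)C)[C@H](C)[C@H](O[Si](C)(C)C(C)(C)C)[C@H]2C=C[C@H]1C/C=C\C/C(C)=C/C(C)=C/CC | intermediate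
39 | 4-methoxyfuran-2(5H)-one | COC1=CC(=O)OC1 | starting material
40 | lithium 4-methoxyfuran-2-olate | [Li]Oc1cc(OC)co1 | intermediate
41 | 5-[(dimethylamino)methyl]-4-methoxyfuran-2(5H)-one | COC1=CC(=O)OC1CN(C)C | intermediate
42 | trimethylammonium iodide of 41 | COC1=CC(=O)OC1C[N+](C)(C)C.[I-] | intermediate
43 | 4-methoxy-5-methylenefuran-2(5H)-one | COC1=CC(=O)OC1=C | intermediate
44 | 3-lithio-4-methoxy-5-methylenefuran-2(5H)-one | COC1=C([Li])C(=O)OC1=C | intermediate
45 | C3 carbinol (epimers at C3) | COC1=C(C(O)[C@@]2(C)[C@@H]3C[C@H](O[Si](C)(C)C(C)(C)C)[C@H](C)[C@H](O[Si](C)(C)C(C)(C)C)[C@H]3C=C[C@H]2C/C=C\C/C(C)=C/C(C)=C/CC)C(=O)OC1=C | intermediate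
46 | 3-acyl-4-methoxy-5-methylene tetronate | COC1=C(C(=O)[C@@]2(C)[C@@H]3C[C@H](O[Si](C)(C)C(C)(C)C)[C@H](C)[C@H](O[Si](C)(C)C(C)(C)C)[C@H]3C=C[C@H]2C/C=C\C/C(C)=C/C(C)=C/CC)C(=O)OC1=C | intermediate
47 | macrocyclic spirotetronate methyl ether, bis-TBS | CC[C@@H]1C[C@]23OC(=O)C(C(=O)[C@@]4(C)[C@@H]5C[C@H](O[Si](C)(C)C(C)(C)C)[C@H](C)[C@H](O[Si](C)(C)C(C)(C)C)[C@H]5C=C[C@H]4C/C=C\C[C@]2(C)C=C1C)=C3OC | intermediate
48 | bis-TBS ether of the target | CC[C@@H]1C[C@]23OC(=O)/C(=C(\O)[C@@]4(C)[C@@H]5C[C@H](O[Si](C)(C)C(C)(C)C)[C@H](C)[C@H](O[Si](C)(C)C(C)(C)C)[C@H]5C=C[C@H]4C/C=C\C[C@]2(C)C=C1C)C3=O | intermediate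
49 | CNP0259772.1 | CC[C@@H]1C[C@]23OC(=O)/C(=C(\O)[C@@]4(C)[C@@H]5C[C@H](O)[C@H](C)[C@H](O)[C@H]5C=C[C@H]4C/C=C\C[C@]2(C)C=C1C)C3=O | target

**Step count**
Total step count: 34. Longest linear sequence: 26 steps (1–5, 8–20, 25–27, 30–34).

**Steps most likely to fail**

Step 10. The metal may insert unproductively into C7–C8, lose CO to give a cyclopropane, insert the neopentyl vinyl group too slowly, or add to the wrong alkene face at C5.

Step 32. The diene carries an inside methyl group and may resist the s-cis geometry. Facial or endo/exo selectivity may be poor, and the methylene tetronate may polymerise.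

The fallback sets out from 36 and 43 and comes back at 47. It reverses the bond order. An intermolecular Diels–Alder reaction of 36 with excess 43 (high pressure, CH2Cl2) gives, after separation, the open-chain spirotetronate F3. Buffered HF·pyridine frees the primary alcohol F4, and Dess–Martin oxidation gives the aldehyde F5. Slow addition of F5 to LDA at high dilution lithiates C2 and closes the 11-membered ring by intramolecular 1,2-addition to the macrocyclic carbinol F6. Dess–Martin oxidation of F6 gives 47.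

Step 17. 1,4-Addition beside quaternary C4 may be slow, so 1,2-addition or β-elimination of the C9 silyloxy group from the enolate could take over.

The fallback sets out from 22 and comes back at 28. It replaces the intermolecular C–C bond formation by a sigmatropic one. A Corey–Bakshi–Shibata reduction, with the catalyst enantiomer chosen for hydride delivery to the β face, gives the axial allylic alcohol F1. A Johnson–Claisen rearrangement (MeC(OEt)3, cat. EtCO2H, 140 °C) transfers a CH2CO2Et group suprafacially to C13 and moves the alkene to C11=C12, which gives the ethyl ester F2. One equivalent of i-Bu2AlH at −78 °C then gives aldehyde 28.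

**Further compounds**
F1 | step 17 | axial C11 allylic alcohol | CC(C)(C)[Si](C)(C)OC[C@@]1(C)[C@@H]2C[C@H](O[Si](C)(C)C(C)(C)C)[C@H](C)[C@H](O[Si](C)(C)C(C)(C)C)[C@H]2[C@@H](O)C=C1
F2 | step 17 | C13 acetic acid ethyl ester | CC(C)(C)[Si](C)(C)OC[C@@]1(C)[C@@H]2C[C@H](O[Si](C)(C)C(C)(C)C)[C@H](C)[C@H](O[Si](C)(C)C(C)(C)C)[C@H]2C=C[C@H]1CC(=O)OCC
F3 | step 32 | open-chain spirotetronate, tris-TBS | CC[C@@H]1C[C@]2(OC(=O)C=C2OC)[C@](C)(C\C=C/C[C@@H]3C=C[C@@H]4[C@@H](O[Si](C)(C)C(C)(C)C)[C@@H](C)[C@@H](O[Si](C)(C)C(C)(C)C)C[C@H]4[C@]3(C)CO[Si](C)(C)C(C)(C)C)C=C1C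
F4 | step 32 | open-chain spirotetronate, C3 alcohol | CC[C@@H]1C[C@]2(OC(=O)C=C2OC)[C@](C)(C\C=C/C[C@@H]3C=C[C@@H]4[C@@H](O[Si](C)(C)C(C)(C)C)[C@@H](C)[C@@H](O[Si](C)(C)C(C)(C)C)C[C@H]4[C@]3(C)CO)C=C1C
F5 | step 32 | open-chain spirotetronate, C3 aldehyde | CC[C@@H]1C[C@]2(OC(=O)C=C2OC)[C@](C)(C\C=C/C[C@@H]3C=C[C@@H]4[C@@H](O[Si](C)(C)C(C)(C)C)[C@@H](C)[C@@H](O[Si](C)(C)C(C)(C)C)C[C@H]4[C@]3(C)C=O)C=C1C
F6 | step 32 | macrocyclic C3 carbinol | CC[C@@H]1C[C@]23OC(=O)C(C(O)[C@@]4(C)[C@@H]5C[C@H](O[Si](C)(C)C(C)(C)C)[C@H](C)[C@H](O[Si](C)(C)C(C)(C)C)[C@H]5C=C[C@H]4C/C=C\C[C@]2(C)C=C1C)=C3OC
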